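1. The target is the fully O-dealkylated form of ether 19; one BBr3 step at the end frees all thirteen hydroxyls.
2. The ring B–O–ring C ether is cut at the C1 oxygen of ring C: copper-catalysed arylation of the less hindered C1 hydroxyl of hydroquinone 12 with ring AB bromide 18 (from 5-bromovanillin by Chan–Lam arylation, Baeyer–Villiger oxidation and methylation).
3. The strategy rests on ring C, a hexasubstituted benzene with para oxygens at C1 and C4, further oxygens at C2 and C6, and aryl rings D and E at C3 and C5; it is built by ring opening of a 4-hydroxy-4-vinylcyclobutenone and 6π closure that forms C4–C5 (Moore rearrangement, 11 to 12).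
4. Cyclobutenone 11 is split into aryl cyclobutenedione 5 (C1, C2, C3 with ring D, C4; from diisopropyl squarate and lithiated 1,3,5-trimethoxybenzene) and an α-methoxy-β-arylvinyllithium (C6, C5 with ring E), released by tin–lithium exchange from a stannane made from the arylacetate through its ketene acetal phosphate.
5. Ring order: rings A, B, D and E are bought as arenes; ring C is the only ring formed (step 6), and the ring AB and ring CDE halves are joined in step 10.

Key step: step 6

Remark on ring labels: ring A is the terminal 3,5-dioxygenated phenoxy ring and ring B the central 1,2,3,5-tetraoxygenated ring; ring C is numbered C1 (O–ring B), C2 (OH), C3 (ring D), C4 (OH), C5 (ring E), C6 (OH).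
Remark on the vinyl unit: deprotonation of a β-(2,4,6-trimethoxyphenyl) enol ether would metalate the ring C–H between two methoxy groups rather than the vinyl C–H, so the vinyllithium is made by tin–lithium exchange; the enolate route used delivers the alkene with the aryl group cis to the metal, hence the E alkene in 11, and this geometry is erased in step 6.
Assumption: 2-(2,4,6-trimethoxyphenyl)acetic acid (6) is taken as a purchasable building block.

Step 1
Reactants: 1 1,3,5-trimethoxybenzene; 2 diisopropyl squarate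
Product: 5 3-isopropoxy-4-(2,4,6-trimethoxyphenyl)cyclobut-3-ene-1,2-dione, via 2,4,6-trimethoxyphenyllithium 3 (not isolated), via squarate aryl adduct 4 (not isolated)
Conditions: n-BuLi, THF, 0 °C to rt; then 2, THF, −78 °C; then 12 M HCl, CH2Cl2, rt
Reagents that add atoms: water (from the aqueous HCl), O
Why: Lithiation of 1 between two methoxy groups (directed ortho-metalation), 1,2-addition of 3 to one squarate carbonyl and acid-catalysed 1,3-oxygen transposition of 4 with loss of isopropanol form the standard squarate route to 3-alkoxy-4-arylcyclobutenediones; the racemic carbinol centre of 4 is lost again in the same flask.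

Step 2
Reactants: 6 2-(2,4,6-trimethoxyphenyl)acetic acid
Product: 7 methyl 2-(2,4,6-trimethoxyphenyl)acetate
Conditions: MeI, K2CO3, DMF, rt
Reagents that add atoms: iodomethane, CI
Why: Carboxylate O-alkylation (SN2 esterification) under mild base is chosen over acid catalysis to spare the very electron-rich ring.

Step 3
Reactants: 7 methyl 2-(2,4,6-trimethoxyphenyl)acetate
Product: 8 (Z)-1-methoxy-2-(2,4,6-trimethoxyphenyl)ethenyl diphenyl phosphate
Conditions: KN(SiMe3)2, THF/DMPU, −78 °C; then (PhO)2P(O)Cl, −78 °C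
Reagents that add atoms: diphenyl chlorophosphate, O=P(Cl)(Oc1ccccc1)Oc1ccccc1
Why: O-Phosphorylation of the potassium ester enolate gives the ketene acetal phosphate; only the benzylic CH2 is acidic enough for the silazide base, and the dissociating K+/DMPU medium is expected to favour the enolate with the aryl group cis to O–K, which sets the Z alkene.

Step 4
Reactants: 8 (Z)-1-methoxy-2-(2,4,6-trimethoxyphenyl)ethenyl diphenyl phosphate
Product: 9 (Z)-[1-methoxy-2-(2,4,6-trimethoxyphenyl)ethenyl]trimethylstannane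
Conditions: Me3SnSnMe3, Pd(PPh3)4 (cat.), LiCl, THF, 65 °C
Reagents that add atoms: hexamethylditin, C[Sn](C)(C)[Sn](C)(C)C
Why: Palladium-catalysed cross-coupling of a ketene acetal phosphate with a distannane (oxidative addition of the C–O bond, Sn–Sn transmetalation, reductive elimination) should replace the phosphate by SnMe3 with retention of alkene geometry.

Step 5
Reactants: 9 (Z)-[1-methoxy-2-(2,4,6-trimethoxyphenyl)ethenyl]trimethylstannane; 5 3-isopropoxy-4-(2,4,6-trimethoxyphenyl)cyclobut-3-ene-1,2-dione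
Product: 11 racemic 4-hydroxy-3-isopropoxy-4-[(E)-1-methoxy-2-(2,4,6-trimethoxyphenyl)vinyl]-2-(2,4,6-trimethoxyphenyl)cyclobut-2-en-1-one, via vinyllithium 10 (not isolated)
Conditions: 9, MeLi, THF, −78 °C; then cannulated into 5, THF, −78 °C; sat. aq. NH4Cl
Reagents that add atoms: none
Why: Tin–lithium exchange at −78 °C releases the α-methoxyvinyllithium with retention and without strong-base deprotonation, and it should add 1,2 to the ketone carbonyl next to the isopropoxy-bearing carbon rather than to the aryl-shielded vinylogous ester carbonyl, as is usual for 3-alkoxycyclobutenediones; the new carbinol stereocentre forms as a racemate and needs no control because step 6 destroys it.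

Step 6
Reactants: 11 racemic 4-hydroxy-3-isopropoxy-4-[(E)-1-methoxy-2-(2,4,6-trimethoxyphenyl)vinyl]-2-(2,4,6-trimethoxyphenyl)cyclobut-2-en-1-one
Product: 12 2-isopropoxy-6-methoxy-3,5-bis(2,4,6-trimethoxyphenyl)benzene-1,4-diol
Conditions: PhMe (degassed), 110 °C, Ar
Reagents that add atoms: none
Why: This is a Moore rearrangement of a 4-alkenyl-4-hydroxycyclobutenone: thermal conrotatory 4π opening of the C(=O)–C(OH) ring bond, with the hydroxyl rotating outward, gives a dienylketene whose vinyl group faces the ketene. The ketene carbon then bonds to the aryl-bearing vinyl carbon in a thermal 6π electrocyclisation, which forms C4–C5 and closes ring C as a cyclohexa-2,4-dienone that enolises to the hydroquinone. No stereocentre is created, and the racemic carbinol centre and the alkene geometry are both erased on aromatisation. Regiochemistry is fixed by connectivity: the ketene oxygen becomes the C4 hydroxyl between rings D and E, and the carbinol oxygen becomes the C1 hydroxyl between the isopropoxy and methoxy groups. The step needs the outward torquoselectivity of the donor hydroxyl, which keeps it from lactonising onto the ketene, and closure with the aryl group on the inner side of the vinyl terminus, which should be tolerated because the sp-hybridised ketene carbon carries no substituent pointing into the forming bond. Exclusion of air keeps the electron-rich hydroquinone from going on to the quinone.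

Step 7
Reactants: 13 5-bromovanillin; 14 (3,5-dimethoxyphenyl)boronic acid
Product: 15 3-bromo-4-(3,5-dimethoxyphenoxy)-5-methoxybenzaldehyde
Conditions: Cu(OAc)2 (30 mol%), pyridine, 4 Å MS, CH2Cl2, O2 (1 atm), rt
Reagents that add atoms: none
Why: Chan–Lam oxidative O-arylation of a phenol with an arylboronic acid runs at room temperature, leaves the aryl bromide and the aldehyde untouched, and is known to work for acidic 2,6-disubstituted phenols.

Step 8
Reactants: 15 3-bromo-4-(3,5-dimethoxyphenoxy)-5-methoxybenzaldehyde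
Product: 17 3-bromo-4-(3,5-dimethoxyphenoxy)-5-methoxyphenol, via aryl formate 16 (not isolated)
Conditions: mCPBA, CH2Cl2, 0 °C to rt; then K2CO3 (cat.), MeOH, rt
Reagents that add atoms: 3-chloroperoxybenzoic acid, OOC(=O)c1cccc(Cl)c1
Why: Baeyer–Villiger (Dakin-type) oxidation with migration of the electron-rich para-aryloxy aryl group gives the aryl formate, which mild methanolysis converts into the phenol.

Step 9
Reactants: 17 3-bromo-4-(3,5-dimethoxyphenoxy)-5-methoxyphenol
Product: 18 1-bromo-2-(3,5-dimethoxyphenoxy)-3,5-dimethoxybenzene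
Conditions: MeI, K2CO3, acetone, 56 °C
Reagents that add atoms: iodomethane, CI
Why: Williamson O-methylation of the phenoxide.

Step 10
Reactants: 12 2-isopropoxy-6-methoxy-3,5-bis(2,4,6-trimethoxyphenyl)benzene-1,4-diol; 18 1-bromo-2-(3,5-dimethoxyphenoxy)-3,5-dimethoxybenzene
Product: 19 4-[2-(3,5-dimethoxyphenoxy)-3,5-dimethoxyphenoxy]-3-isopropoxy-5-methoxy-2,6-bis(2,4,6-trimethoxyphenyl)phenol
Conditions: CuI (20 mol%), picolinic acid (40 mol%), K3PO4, DMSO (degassed), 100 °C, Ar
Reagents that add atoms: none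
Why: In this ligand-accelerated Ullmann diaryl ether synthesis the C1 phenoxide, flanked only by alkoxy groups, should be arylated while the C4 oxygen buried between two 2,6-dimethoxyphenyl rings stays free; degassed conditions keep the hydroquinone from oxidising to the quinone.

Step 11
Reactants: 19 4-[2-(3,5-dimethoxyphenoxy)-3,5-dimethoxyphenoxy]-3-isopropoxy-5-methoxy-2,6-bis(2,4,6-trimethoxyphenyl)phenol
Product: 20 CNP0228669.0, 2-[2-(3,5-dihydroxyphenoxy)-3,5-dihydroxyphenoxy]-4,6-bis(2,4,6-trihydroxyphenyl)benzene-1,3,5-triol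
Conditions: BBr3 (excess), CH2Cl2, −78 °C to rt; then degassed H2O, 0 °C
Reagents that add atoms: none
Why: BBr3 cleavage of alkyl aryl ethers (Lewis acid complexation, bromide attack at the alkyl carbon) should remove the eleven methyl groups and the isopropyl group, while the two diaryl ether bonds offer no sp3 carbon to bromide and survive.

Compound list
1 | 1,3,5-trimethoxybenzene | COc1cc(OC)cc(OC)c1 | starting material
2 | diisopropyl squarate (3,4-diisopropoxycyclobut-3-ene-1,2-dione) | CC(C)OC1=C(OC(C)C)C(=O)C1=O | starting material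
3 | 2,4,6-trimethoxyphenyllithium | [Li]c1c(OC)cc(OC)cc1OC | intermediate
4 | racemic 4-hydroxy-2,3-diisopropoxy-4-(2,4,6-trimethoxyphenyl)cyclobut-2-en-1-one | CC(C)OC1=C(OC(C)C)C(O)(c2c(OC)cc(OC)cc2OC)C1=O | intermediate
5 | 3-isopropoxy-4-(2,4,6-trimethoxyphenyl)cyclobut-3-ene-1,2-dione | CC(C)OC1=C(c2c(OC)cc(OC)cc2OC)C(=O)C1=O | intermediate
6 | 2-(2,4,6-trimethoxyphenyl)acetic acid | COc1cc(OC)c(CC(=O)O)c(OC)c1 | starting material
7 | methyl 2-(2,4,6-trimethoxyphenyl)acetate | COC(=O)Cc1c(OC)cc(OC)cc1OC | intermediate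
8 | (Z)-1-methoxy-2-(2,4,6-trimethoxyphenyl)ethenyl diphenyl phosphate (aryl cis to the phosphate oxygen) | CO/C(OP(=O)(Oc1ccccc1)Oc1ccccc1)=C/c1c(OC)cc(OC)cc1OC | intermediate
9 | (Z)-[1-methoxy-2-(2,4,6-trimethoxyphenyl)ethenyl]trimethylstannane (aryl cis to tin) | CO/C([Sn](C)(C)C)=C/c1c(OC)cc(OC)cc1OC | intermediate
10 | (E)-[1-methoxy-2-(2,4,6-trimethoxyphenyl)ethenyl]lithium (aryl cis to lithium) | CO/C([Li])=C/c1c(OC)cc(OC)cc1OC | intermediate
11 | racemic 4-hydroxy-3-isopropoxy-4-[(E)-1-methoxy-2-(2,4,6-trimethoxyphenyl)vinyl]-2-(2,4,6-trimethoxyphenyl)cyclobut-2-en-1-one (aryl cis to the carbinol carbon) | CC(C)OC1=C(c2c(OC)cc(OC)cc2OC)C(=O)C1(O)/C(OC)=C\c1c(OC)cc(OC)cc1OC | intermediate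
12 | 2-isopropoxy-6-methoxy-3,5-bis(2,4,6-trimethoxyphenyl)benzene-1,4-diol | COc1c(O)c(OC(C)C)c(-c2c(OC)cc(OC)cc2OC)c(O)c1-c1c(OC)cc(OC)cc1OC | intermediate
13 | 5-bromovanillin (3-bromo-4-hydroxy-5-methoxybenzaldehyde) | COc1cc(C=O)cc(Br)c1O | starting material
14 | (3,5-dimethoxyphenyl)boronic acid | COc1cc(OC)cc(B(O)O)c1 | starting material
15 | 3-bromo-4-(3,5-dimethoxyphenoxy)-5-methoxybenzaldehyde | COc1cc(OC)cc(Oc2c(Br)cc(C=O)cc2OC)c1 | intermediate
16 | 3-bromo-4-(3,5-dimethoxyphenoxy)-5-methoxyphenyl formate | COc1cc(OC)cc(Oc2c(Br)cc(OC=O)cc2OC)c1 | intermediate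
17 | 3-bromo-4-(3,5-dimethoxyphenoxy)-5-methoxyphenol | COc1cc(OC)cc(Oc2c(Br)cc(O)cc2OC)c1 | intermediate
18 | 1-bromo-2-(3,5-dimethoxyphenoxy)-3,5-dimethoxybenzene | COc1cc(OC)cc(Oc2c(Br)cc(OC)cc2OC)c1 | intermediate
19 | 4-[2-(3,5-dimethoxyphenoxy)-3,5-dimethoxyphenoxy]-3-isopropoxy-5-methoxy-2,6-bis(2,4,6-trimethoxyphenyl)phenol | COc1cc(OC)cc(Oc2c(OC)cc(OC)cc2Oc2c(OC(C)C)c(-c3c(OC)cc(OC)cc3OC)c(O)c(-c3c(OC)cc(OC)cc3OC)c2OC)c1 | intermediate
20 | CNP0228669.0, 2-[2-(3,5-dihydroxyphenoxy)-3,5-dihydroxyphenoxy]-4,6-bis(2,4,6-trihydroxyphenyl)benzene-1,3,5-triol | Oc1cc(O)cc(Oc2c(O)cc(O)cc2Oc2c(O)c(-c3c(O)cc(O)cc3O)c(O)c(-c3c(O)cc(O)cc3O)c2O)c1 | target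

Total step count: 11
Longest linear sequence: 7 steps (steps 2, 3, 4, 5, 6, 10, 11, from acid 6)

Steps most likely to fail

Step 10. The hydroquinone dianion may be oxidised to the quinone under basic copper conditions, or the coupling of two hindered, electron-rich partners may stall. The fallback sets out from 12 and takes the redox-labile hydroquinone out of play before the ether is made. Silylation of the less hindered C1 hydroxyl (t-BuMe2SiCl, imidazole, DMF) should give 4-[(tert-butyldimethylsilyl)oxy]-3-isopropoxy-5-methoxy-2,6-bis(2,4,6-trimethoxyphenyl)phenol F1. Methylation of the remaining C4 hydroxyl (NaH, MeI, DMF, 0 °C) should give tert-butyl[2-isopropoxy-4,6-dimethoxy-3,5-bis(2,4,6-trimethoxyphenyl)phenoxy]dimethylsilane F2. Bu4NF in THF then frees the monophenol 2-isopropoxy-4,6-dimethoxy-3,5-bis(2,4,6-trimethoxyphenyl)phenol F3, which can no longer form a quinone. F3 is joined to bromide 18 by palladium-catalysed C–O coupling (Pd(OAc)2, 2-di-tert-butylphosphino-2',4',6'-triisopropylbiphenyl, K3PO4, toluene, 100 °C) to give 1-[2-(3,5-dimethoxyphenoxy)-3,5-dimethoxyphenoxy]-2-isopropoxy-4,6-dimethoxy-3,5-bis(2,4,6-trimethoxyphenyl)benzene F4. The BBr3 conditions of step 11 cleave its thirteen alkyl ethers, and the route is rejoined at 20.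

Step 6. Electrocyclisation may be slowed by the aryl group on the inner side of the vinyl terminus; the reversibly formed ketene could then be drained by lactonisation of the free hydroxyl or by decomposition. The fallback sets out from 11 and runs the rearrangement on the O-silylated carbinol, which cannot lactonise and tolerates a higher temperature. Silylation (Et3SiOTf, 2,6-lutidine, CH2Cl2, −78 °C) should give racemic 3-isopropoxy-4-[(E)-1-methoxy-2-(2,4,6-trimethoxyphenyl)vinyl]-4-(triethylsilyloxy)-2-(2,4,6-trimethoxyphenyl)cyclobut-2-en-1-one F5. Thermolysis in degassed xylene at 140 °C should give the mono-silylated hydroquinone 3-isopropoxy-5-methoxy-4-(triethylsilyloxy)-2,6-bis(2,4,6-trimethoxyphenyl)phenol F6. Desilylation (Bu4NF, AcOH, THF, 0 °C, Ar) returns the route at 12.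

Step 11. Cleavage of the twelve alkyl ethers may stop short, and the free polyphenol may degrade by air oxidation during isolation. The fallback sets out from 19 and changes from direct isolation to capture and release. The crude product of the BBr3 treatment is not isolated but exhaustively acetylated (Ac2O, pyridine, DMAP) to the trideca-O-acetate of 20, 2-[2-(3,5-diacetoxyphenoxy)-3,5-diacetoxyphenoxy]-4,6-bis(2,4,6-triacetoxyphenyl)benzene-1,3,5-triyl triacetate F7. This stable ester can be purified on silica, and partly dealkylated material can be separated and resubmitted. Zemplén deacetylation (NaOMe cat., degassed MeOH, then acidic ion-exchange resin) returns the route at 20.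

Further compounds
F1 | step 10 | 4-[(tert-butyldimethylsilyl)oxy]-3-isopropoxy-5-methoxy-2,6-bis(2,4,6-trimethoxyphenyl)phenol | COc1c(O[Si](C)(C)C(C)(C)C)c(OC(C)C)c(-c2c(OC)cc(OC)cc2OC)c(O)c1-c1c(OC)cc(OC)cc1OC
F2 | step 10 | tert-butyl[2-isopropoxy-4,6-dimethoxy-3,5-bis(2,4,6-trimethoxyphenyl)phenoxy]dimethylsilane | COc1c(O[Si](C)(C)C(C)(C)C)c(OC(C)C)c(-c2c(OC)cc(OC)cc2OC)c(OC)c1-c1c(OC)cc(OC)cc1OC
F3 | step 10 | 2-isopropoxy-4,6-dimethoxy-3,5-bis(2,4,6-trimethoxyphenyl)phenol | COc1c(O)c(OC(C)C)c(-c2c(OC)cc(OC)cc2OC)c(OC)c1-c1c(OC)cc(OC)cc1OC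
F4 | step 10 | 1-[2-(3,5-dimethoxyphenoxy)-3,5-dimethoxyphenoxy]-2-isopropoxy-4,6-dimethoxy-3,5-bis(2,4,6-trimethoxyphenyl)benzene | COc1cc(OC)cc(Oc2c(OC)cc(OC)cc2Oc2c(OC(C)C)c(-c3c(OC)cc(OC)cc3OC)c(OC)c(-c3c(OC)cc(OC)cc3OC)c2OC)c1
F5 | step 6 | racemic 3-isopropoxy-4-[(E)-1-methoxy-2-(2,4,6-trimethoxyphenyl)vinyl]-4-(triethylsilyloxy)-2-(2,4,6-trimethoxyphenyl)cyclobut-2-en-1-one | CC[Si](CC)(CC)OC1(/C(OC)=C\c2c(OC)cc(OC)cc2OC)C(OC(C)C)=C(c2c(OC)cc(OC)cc2OC)C1=O
F6 | step 6 | 3-isopropoxy-5-methoxy-4-(triethylsilyloxy)-2,6-bis(2,4,6-trimethoxyphenyl)phenol | COc1c(O[Si](CC)(CC)CC)c(OC(C)C)c(-c2c(OC)cc(OC)cc2OC)c(O)c1-c1c(OC)cc(OC)cc1OC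
F7 | step 11 | 2-[2-(3,5-diacetoxyphenoxy)-3,5-diacetoxyphenoxy]-4,6-bis(2,4,6-triacetoxyphenyl)benzene-1,3,5-triyl triacetate | CC(=O)Oc1cc(OC(C)=O)cc(Oc2c(OC(C)=O)cc(OC(C)=O)cc2Oc2c(OC(C)=O)c(-c3c(OC(C)=O)cc(OC(C)=O)cc3OC(C)=O)c(OC(C)=O)c(-c3c(OC(C)=O)cc(OC(C)=O)cc3OC(C)=O)c2OC(C)=O)c1
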